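**Retrosynthetic overview**
- The target is reached by hydrogenolysis of its 5,7,4'-tribenzyl ether. The C8 methoxy group is traced back through C8–Br to C8–H, the only free position of ring A.
- Ring C is the only ring that is built. The strategy rests on the fact that O1–C8a and C4–C4a sit on neighbouring carbons of ring A, with C4a next to the oxygenated C5 and C8a next to C8, which may stay C–H. A 3-alkoxyaryne can therefore deliver oxygen to C8a and the acyl group to C4a.
- Both bonds come from one aryne inserting into the C–O bond of a β-methoxyacrylic acid that carries ring B and the C3 methoxy group. The liberated phenoxide then forms O1–C2 by displacing the β-methoxy group.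
- The aryne precursor is made from methyl 3,5-dihydroxy-4-methoxybenzoate (benzylation, reduction, oxidation, Baeyer–Villiger, ortho-bromination, retro-Brook silylation and triflation).
- The acid is made from 2,5-dimethoxyphenol and ethyl methoxyacetate (benzylation, formylation, aldol, oxidation, enol O-methylation, saponification).

Key step: step 13

Assumption: enol ether 18 and acid 19 are drawn as E isomers (the two vinylic methoxy groups trans); this geometry is erased when ring C closes, so the Z isomer or a mixture would be carried through in the same way.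

**Route**

Step 1
Reactants: 1 methyl 3,5-dihydroxy-4-methoxybenzoate
Product: 2 methyl 3,5-bis(benzyloxy)-4-methoxybenzoate
Conditions: BnBr (2.2 equiv), K2CO3, DMF, 60 °C
Reagents that add atoms: benzyl bromide, BrCc1ccccc1
Why: Williamson etherification of both phenols with a reactive benzylic bromide, under which the methyl ester is untouched.

Step 2
Reactants: 2 methyl 3,5-bis(benzyloxy)-4-methoxybenzoate
Product: 3 [3,5-bis(benzyloxy)-4-methoxyphenyl]methanol
Conditions: LiAlH4, THF, 0 °C to rt; aqueous work-up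
Reagents that add atoms: none
Why: Hydride reduction of the benzoate ester to the benzylic alcohol, which leaves aryl benzyl and methyl ethers alone.

Step 3
Reactants: 3 [3,5-bis(benzyloxy)-4-methoxyphenyl]methanol
Product: 4 3,5-bis(benzyloxy)-4-methoxybenzaldehyde
Conditions: activated MnO2, CH2Cl2, rt
Reagents that add atoms: none
Why: MnO2 oxidises benzylic alcohols selectively to the aldehyde without over-oxidation.

Step 4
Reactants: 4 3,5-bis(benzyloxy)-4-methoxybenzaldehyde
Product: 6 3,5-bis(benzyloxy)-4-methoxyphenol, via aryl formate 5 (not isolated)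
Conditions: mCPBA, CH2Cl2, 0 °C to rt; then K2CO3 (cat.), MeOH, rt
Reagents that add atoms: mCPBA, OOC(=O)c1cccc(Cl)c1
Why: Baeyer–Villiger (Dakin-type) oxidation in which the electron-rich aryl group with a para methoxy donor migrates in preference to hydrogen, and the resulting formate is cleaved by mild methanolysis.

Step 5
Reactants: 6 3,5-bis(benzyloxy)-4-methoxyphenol
Product: 7 3,5-bis(benzyloxy)-2-bromo-4-methoxyphenol
Conditions: NBS (1.0 equiv), CH2Cl2, −40 to 0 °C
Reagents that add atoms: N-bromosuccinimide, O=C1CCC(=O)N1Br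
Why: Electrophilic aromatic bromination of a phenol whose para position is blocked goes ortho to the hydroxyl, and the two ortho positions are equivalent by symmetry, so one equivalent at low temperature should give a single monobromide.

Step 6
Reactants: 7 3,5-bis(benzyloxy)-2-bromo-4-methoxyphenol
Product: 10 3,5-bis(benzyloxy)-4-methoxy-2-(trimethylsilyl)phenyl trifluoromethanesulfonate, via aryl trimethylsilyl ether 8 (not isolated), via lithium 2-silylphenoxide 9 (not isolated)
Conditions: (Me3Si)2NH, THF, reflux, then concentrate; n-BuLi, THF, −100 to −78 °C; Tf2O, −78 °C to rt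
Reagents that add atoms: hexamethyldisilazane, C[Si](C)(C)N[Si](C)(C)C; trifluoromethanesulfonic anhydride, O=S(=O)(OS(=O)(=O)C(F)(F)F)C(F)(F)F
Why: O-silylation, bromine–lithium exchange and the 1,3 O-to-C silyl shift (retro-Brook rearrangement) give the ortho-silyl phenoxide, which is triflated in the same flask, the standard entry to ortho-silylaryl triflates.

Step 7
Reactants: 11 2,5-dimethoxyphenol
Product: 12 2-(benzyloxy)-1,4-dimethoxybenzene
Conditions: BnBr, K2CO3, DMF, 60 °C
Reagents that add atoms: benzyl bromide, BrCc1ccccc1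
Why: Williamson etherification of the single phenol.

Step 8
Reactants: 12 2-(benzyloxy)-1,4-dimethoxybenzene
Product: 14 4-(benzyloxy)-2,5-dimethoxybenzaldehyde, via aryl iminium salt 13 (not isolated)
Conditions: POCl3, DMF, 0 to 70 °C; then ice-water
Reagents that add atoms: N,N-dimethylformamide, CN(C)C=O; water, O
Why: Vilsmeier–Haack formylation of a 1,2,4-trialkoxybenzene goes to the carbon para to the benzyloxy group and ortho to a methoxy group, since the site between two alkoxy groups is hindered and the remaining one has only one activating neighbour.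

Step 9
Reactants: 14 4-(benzyloxy)-2,5-dimethoxybenzaldehyde; 15 ethyl methoxyacetate
Product: 16 ethyl 3-[4-(benzyloxy)-2,5-dimethoxyphenyl]-3-hydroxy-2-methoxypropanoate (racemic mixture of diastereomers)
Conditions: LiN(iPr)2 (commercial solution), THF, −78 °C, 15 then 14; aqueous NH4Cl
Reagents that add atoms: none
Why: Aldol addition of the lithium enolate of the α-alkoxy ester to a non-enolisable aryl aldehyde; the two new stereocentres are formed without control and are both removed in steps 10 and 11.

Step 10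
Reactants: 16 ethyl 3-[4-(benzyloxy)-2,5-dimethoxyphenyl]-3-hydroxy-2-methoxypropanoate
Product: 17 ethyl 3-[4-(benzyloxy)-2,5-dimethoxyphenyl]-2-methoxy-3-oxopropanoate (racemic)
Conditions: Dess–Martin periodinane (1.2 equiv), CH2Cl2, 0 °C to rt
Reagents that add atoms: none
Why: Dess–Martin oxidation of the benzylic secondary alcohol to the ketone under neutral conditions, with only a slight excess so that the α-position of the β-keto ester is not oxidised further.

Step 11
Reactants: 17 ethyl 3-[4-(benzyloxy)-2,5-dimethoxyphenyl]-2-methoxy-3-oxopropanoate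
Product: 18 ethyl (E)-3-[4-(benzyloxy)-2,5-dimethoxyphenyl]-2,3-dimethoxyprop-2-enoate
Conditions: Cs2CO3, Me2SO4, DMF, 0 °C to rt
Reagents that add atoms: dimethyl sulfate, COS(=O)(=O)OC
Why: O-alkylation of the dissociated cesium enolate of an α-substituted β-keto ester with a hard electrophile in a dipolar aprotic solvent should favour the enol ether over C-methylation at the fully substituted α-carbon.

Step 12
Reactants: 18 ethyl (E)-3-[4-(benzyloxy)-2,5-dimethoxyphenyl]-2,3-dimethoxyprop-2-enoate
Product: 19 (E)-3-[4-(benzyloxy)-2,5-dimethoxyphenyl]-2,3-dimethoxyprop-2-enoic acid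
Conditions: LiOH·H2O, THF/MeOH/H2O, 40 °C; then 1 M HCl to pH 3–4, 0 °C
Reagents that add atoms: lithium hydroxide, [Li+].[OH-]
Why: Saponification of the ethyl ester, in which the vinylogous carbonate enol ether is stable to base and to brief cold acidification.

Step 13
Reactants: 10 3,5-bis(benzyloxy)-4-methoxy-2-(trimethylsilyl)phenyl trifluoromethanesulfonate; 19 (E)-3-[4-(benzyloxy)-2,5-dimethoxyphenyl]-2,3-dimethoxyprop-2-enoic acid
Product: 22 5,7-bis(benzyloxy)-2-[4-(benzyloxy)-2,5-dimethoxyphenyl]-3,6-dimethoxy-4H-chromen-4-one, via aryne 20 (not isolated), via ortho-acyl phenoxide 21 (not isolated)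
Conditions: 10 (1.5 equiv), CsF (4 equiv), THF, 125 °C, sealed tube
Reagents that add atoms: none
Why: Proposed new method: fluoride removes the silyl group of 10 and triflate leaves to give aryne 20; the carboxylate of 19 adds to the aryne carbon that has no oxygen neighbour (future C8a), the aryl anion formed beside the benzyloxy group attacks the ester carbonyl through a four-membered ring that opens to the ortho-acyl phenoxide 21 (bonds O1–C8a and C4–C4a), and this phenoxide adds to the β-carbon of the methoxy enone and expels methoxide (bond O1–C2). The closest known reaction types are the fluoride-induced insertion of arynes into the C–O bond of carboxylic acids to give ortho-hydroxyaryl ketones, the aryne–salicylate route to xanthones, and the closure of ortho-hydroxyaryl β-alkoxy enones to chromones; their combination with a β-methoxyacrylic acid in one flask is the new element. Ring C closes by 6-endo-trig oxa-Michael addition followed by β-elimination, so the alkene geometry of 19 does not matter. No stereocentre is formed. The step needs regioselective addition to the unsymmetrical aryne, and this is secured by the single benzyloxy group flanking the triple bond, whose inductive pull stabilises the aryl anion on the adjacent carbon and sends the oxygen nucleophile to the remote carbon, while the other flank is C–H and becomes C8. The aprotic medium and high temperature are chosen so that acyl transfer outruns protonation of the aryl anion, the acid itself being the only proton source.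

Step 14
Reactants: 22 5,7-bis(benzyloxy)-2-[4-(benzyloxy)-2,5-dimethoxyphenyl]-3,6-dimethoxy-4H-chromen-4-one
Product: 23 5,7-bis(benzyloxy)-2-[4-(benzyloxy)-2,5-dimethoxyphenyl]-8-bromo-3,6-dimethoxy-4H-chromen-4-one
Conditions: NBS (1.05 equiv), DMF, 0 °C to rt
Reagents that add atoms: N-bromosuccinimide, O=C1CCC(=O)N1Br
Why: Electrophilic aromatic bromination at C8, the only C–H of ring A, which is activated by three ortho or para oxygens (O1, 7-OBn, 5-OBn) and should be more nucleophilic than the two ring B positions, one crowded between two alkoxy groups and the other activated by a single one.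

Step 15
Reactants: 23 5,7-bis(benzyloxy)-2-[4-(benzyloxy)-2,5-dimethoxyphenyl]-8-bromo-3,6-dimethoxy-4H-chromen-4-one
Product: 24 5,7-bis(benzyloxy)-2-[4-(benzyloxy)-2,5-dimethoxyphenyl]-3,6,8-trimethoxy-4H-chromen-4-one
Conditions: NaOMe (excess), CuBr (0.3 equiv), DMF/MeOH, 110 °C
Reagents that add atoms: sodium methoxide, [Na+].[O-]C
Why: Copper-catalysed Ullmann-type methoxylation of an electron-rich aryl bromide, a standard conversion of 8-bromoflavone ethers into 8-methoxyflavones.

Step 16
Reactants: 24 5,7-bis(benzyloxy)-2-[4-(benzyloxy)-2,5-dimethoxyphenyl]-3,6,8-trimethoxy-4H-chromen-4-one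
Product: 25 5,7-dihydroxy-2-(4-hydroxy-2,5-dimethoxyphenyl)-3,6,8-trimethoxy-4H-chromen-4-one (5,7,4'-trihydroxy-3,6,8,2',5'-pentamethoxyflavone)
Conditions: H2 (1 atm), 10% Pd/C, EtOAc/MeOH, rt
Reagents that add atoms: none
Why: Hydrogenolysis of the three benzyl aryl ethers, under which the tetrasubstituted C2=C3 bond of the chromone and the methyl ethers are not reduced.

**Compound list**
1 | methyl 3,5-dihydroxy-4-methoxybenzoate | COC(=O)c1cc(O)c(OC)c(O)c1 | starting material
2 | methyl 3,5-bis(benzyloxy)-4-methoxybenzoate | COC(=O)c1cc(OCc2ccccc2)c(OC)c(OCc2ccccc2)c1 | intermediate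
3 | [3,5-bis(benzyloxy)-4-methoxyphenyl]methanol | COc1c(OCc2ccccc2)cc(CO)cc1OCc1ccccc1 | intermediate
4 | 3,5-bis(benzyloxy)-4-methoxybenzaldehyde | COc1c(OCc2ccccc2)cc(C=O)cc1OCc1ccccc1 | intermediate
5 | 3,5-bis(benzyloxy)-4-methoxyphenyl formate | COc1c(OCc2ccccc2)cc(OC=O)cc1OCc1ccccc1 | intermediate (not isolated)
6 | 3,5-bis(benzyloxy)-4-methoxyphenol | COc1c(OCc2ccccc2)cc(O)cc1OCc1ccccc1 | intermediate
7 | 3,5-bis(benzyloxy)-2-bromo-4-methoxyphenol | COc1c(OCc2ccccc2)cc(O)c(Br)c1OCc1ccccc1 | intermediate
8 | [3,5-bis(benzyloxy)-2-bromo-4-methoxyphenoxy]trimethylsilane | COc1c(OCc2ccccc2)cc(O[Si](C)(C)C)c(Br)c1OCc1ccccc1 | intermediate (not isolated)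
9 | lithium 3,5-bis(benzyloxy)-4-methoxy-2-(trimethylsilyl)phenolate | [Li+].COc1c(OCc2ccccc2)cc([O-])c([Si](C)(C)C)c1OCc1ccccc1 | intermediate (not isolated)
10 | 3,5-bis(benzyloxy)-4-methoxy-2-(trimethylsilyl)phenyl trifluoromethanesulfonate | COc1c(OCc2ccccc2)cc(OS(=O)(=O)C(F)(F)F)c([Si](C)(C)C)c1OCc1ccccc1 | intermediate
11 | 2,5-dimethoxyphenol | COc1ccc(OC)c(O)c1 | starting material
12 | 2-(benzyloxy)-1,4-dimethoxybenzene | COc1ccc(OC)c(OCc2ccccc2)c1 | intermediate
13 | [4-(benzyloxy)-2,5-dimethoxyphenyl]methylidene(dimethyl)ammonium dichlorophosphate | C[N+](C)=Cc1cc(OC)c(OCc2ccccc2)cc1OC.[O-]P(=O)(Cl)Cl | intermediate (not isolated)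
14 | 4-(benzyloxy)-2,5-dimethoxybenzaldehyde | COc1cc(OCc2ccccc2)c(OC)cc1C=O | intermediate
15 | ethyl methoxyacetate | COCC(=O)OCC | starting material
16 | ethyl 3-[4-(benzyloxy)-2,5-dimethoxyphenyl]-3-hydroxy-2-methoxypropanoate (racemic mixture of diastereomers) | CCOC(=O)C(OC)C(O)c1cc(OC)c(OCc2ccccc2)cc1OC | intermediate
17 | ethyl 3-[4-(benzyloxy)-2,5-dimethoxyphenyl]-2-methoxy-3-oxopropanoate (racemic) | CCOC(=O)C(OC)C(=O)c1cc(OC)c(OCc2ccccc2)cc1OC | intermediate
18 | ethyl (E)-3-[4-(benzyloxy)-2,5-dimethoxyphenyl]-2,3-dimethoxyprop-2-enoate | CO/C(=C(/OC)C(=O)OCC)c1cc(OC)c(OCc2ccccc2)cc1OC | intermediate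
19 | (E)-3-[4-(benzyloxy)-2,5-dimethoxyphenyl]-2,3-dimethoxyprop-2-enoic acid | CO/C(=C(/OC)C(=O)O)c1cc(OC)c(OCc2ccccc2)cc1OC | intermediate
20 | 3,5-bis(benzyloxy)-4-methoxybenzyne (1,2-didehydro arene) | COC1=C(OCc2ccccc2)C#CC=C1OCc1ccccc1 | intermediate (not isolated)
21 | (E)-1-[2,4-bis(benzyloxy)-6-hydroxy-3-methoxyphenyl]-3-[4-(benzyloxy)-2,5-dimethoxyphenyl]-2,3-dimethoxyprop-2-en-1-one (present as its phenoxide) | CO/C(=C(/OC)C(=O)c1c(O)cc(OCc2ccccc2)c(OC)c1OCc1ccccc1)c1cc(OC)c(OCc2ccccc2)cc1OC | intermediate (not isolated)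
22 | 5,7-bis(benzyloxy)-2-[4-(benzyloxy)-2,5-dimethoxyphenyl]-3,6-dimethoxy-4H-chromen-4-one | COc1c(OCc2ccccc2)cc2oc(-c3cc(OC)c(OCc4ccccc4)cc3OC)c(OC)c(=O)c2c1OCc1ccccc1 | intermediate
23 | 5,7-bis(benzyloxy)-2-[4-(benzyloxy)-2,5-dimethoxyphenyl]-8-bromo-3,6-dimethoxy-4H-chromen-4-one | COc1c(OCc2ccccc2)c(Br)c2oc(-c3cc(OC)c(OCc4ccccc4)cc3OC)c(OC)c(=O)c2c1OCc1ccccc1 | intermediate
24 | 5,7-bis(benzyloxy)-2-[4-(benzyloxy)-2,5-dimethoxyphenyl]-3,6,8-trimethoxy-4H-chromen-4-one | COc1c(OCc2ccccc2)c(OC)c2oc(-c3cc(OC)c(OCc4ccccc4)cc3OC)c(OC)c(=O)c2c1OCc1ccccc1 | intermediate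
25 | 5,7-dihydroxy-2-(4-hydroxy-2,5-dimethoxyphenyl)-3,6,8-trimethoxy-4H-chromen-4-one | COc1cc(-c2oc3c(OC)c(O)c(OC)c(O)c3c(=O)c2OC)c(OC)cc1O | target

**Step count**
Total: 16 steps. Longest linear sequence: 10 steps (steps 1–6 or 7–12, then 13–16).

**Steps most likely to fail**

Step 13. The aryl anion may be protonated before it transfers the acyl group, which would stop at the simple aryl ester; it may instead attack the β-carbon of the acrylate; or the ring closure may stall at the open ketone. The fallback sets out from bromophenol 7 and acid 19 and replaces the aryne by an anionic Fries sequence. The two are coupled with EDC·HCl and DMAP in CH2Cl2 to give the aryl ester 3,5-bis(benzyloxy)-2-bromo-4-methoxyphenyl (E)-3-[4-(benzyloxy)-2,5-dimethoxyphenyl]-2,3-dimethoxyprop-2-enoate F1. Treatment of this ester with n-BuLi in THF at −100 °C should bring about bromine–lithium exchange and the 1,3 O-to-C acyl shift to the lithium salt of 21. That salt should close with loss of methoxide on warming, with a finish in TsOH/toluene at 80 °C if open ketone remains, and the route is rejoined at 22.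

Step 14. Bromination may also take place on ring B, or go twice. The fallback sets out from 22 and raises the reactivity of C8 by freeing the para phenol. BCl3 (1.1 equiv, CH2Cl2, −78 °C) should cleave the peri 5-O-benzyl ether selectively through chelation to the C4 carbonyl and give 7-(benzyloxy)-2-[4-(benzyloxy)-2,5-dimethoxyphenyl]-5-hydroxy-3,6-dimethoxy-4H-chromen-4-one F2. NBS at −20 °C should then brominate para to the free hydroxyl to give 7-(benzyloxy)-2-[4-(benzyloxy)-2,5-dimethoxyphenyl]-8-bromo-5-hydroxy-3,6-dimethoxy-4H-chromen-4-one F3. Re-benzylation (BnBr, K2CO3, DMF) returns to the route at 23.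

Step 15. The C–Br bond may be reduced instead of substituted, or methoxide may attack C2 and open the pyranone ring. The fallback sets out from 23 and installs the oxygen through boron. Miyaura borylation (B2pin2, PdCl2(dppf), KOAc, dioxane, 90 °C) should give 5,7-bis(benzyloxy)-2-[4-(benzyloxy)-2,5-dimethoxyphenyl]-3,6-dimethoxy-8-(4,4,5,5-tetramethyl-1,3,2-dioxaborolan-2-yl)-4H-chromen-4-one F4. Mild oxidation (NaBO3·4H2O, THF/H2O, rt) should give 5,7-bis(benzyloxy)-2-[4-(benzyloxy)-2,5-dimethoxyphenyl]-8-hydroxy-3,6-dimethoxy-4H-chromen-4-one F5. Methylation (MeI, K2CO3, acetone) returns to the route at 24.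

**Further compounds**
F1 | step 13 | 3,5-bis(benzyloxy)-2-bromo-4-methoxyphenyl (E)-3-[4-(benzyloxy)-2,5-dimethoxyphenyl]-2,3-dimethoxyprop-2-enoate | CO/C(=C(/OC)C(=O)Oc1cc(OCc2ccccc2)c(OC)c(OCc2ccccc2)c1Br)c1cc(OC)c(OCc2ccccc2)cc1OC
F2 | step 14 | 7-(benzyloxy)-2-[4-(benzyloxy)-2,5-dimethoxyphenyl]-5-hydroxy-3,6-dimethoxy-4H-chromen-4-one | COc1c(OCc2ccccc2)cc2oc(-c3cc(OC)c(OCc4ccccc4)cc3OC)c(OC)c(=O)c2c1O
F3 | step 14 | 7-(benzyloxy)-2-[4-(benzyloxy)-2,5-dimethoxyphenyl]-8-bromo-5-hydroxy-3,6-dimethoxy-4H-chromen-4-one | COc1c(OCc2ccccc2)c(Br)c2oc(-c3cc(OC)c(OCc4ccccc4)cc3OC)c(OC)c(=O)c2c1O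
F4 | step 15 | 5,7-bis(benzyloxy)-2-[4-(benzyloxy)-2,5-dimethoxyphenyl]-3,6-dimethoxy-8-(4,4,5,5-tetramethyl-1,3,2-dioxaborolan-2-yl)-4H-chromen-4-one | COc1c(OCc2ccccc2)c(B2OC(C)(C)C(C)(C)O2)c2oc(-c3cc(OC)c(OCc4ccccc4)cc3OC)c(OC)c(=O)c2c1OCc1ccccc1
F5 | step 15 | 5,7-bis(benzyloxy)-2-[4-(benzyloxy)-2,5-dimethoxyphenyl]-8-hydroxy-3,6-dimethoxy-4H-chromen-4-one | COc1c(OCc2ccccc2)c(O)c2oc(-c3cc(OC)c(OCc4ccccc4)cc3OC)c(OC)c(=O)c2c1OCc1ccccc1
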